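**Strategy.** The target is cut at the bond between C4 of the upper chromane (ring C) and C6 of the lower ring A, which makes both halves the same monomer, (2R,3R,4S)-epioritin-4β-ol. The key step is a biomimetic cross-coupling. Monovalent silver ionizes the 4-benzylsulfanyl derivative of the monomer to a C4 cation stabilized by the para O7 and ortho O1 of ring A. C6 of a second, unprotected monomer (ortho to its 7-OH, para to its O1) attacks anti to the 3-OH. One operation forms the interflavanyl bond, sets C4 and delivers the unprotected target. The monomer comes from daphnetin through an enantioenriched flav-3-ene.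

Key step: step 9

Remark: flavan numbering is used (ring A benzo, ring B 2-aryl, ring C pyran) and TBS = tert-butyldimethylsilyl; in step 4 either enantiomer of the tartaric-acid-derived catalyst is assumed to be available, and the one that gives the (S)-chromene is used after its sense of induction is confirmed on a first run.

Step 1
Reactants: 1 daphnetin (7,8-dihydroxy-2H-chromen-2-one)
Product: 2 7,8-bis(TBSO)-2H-chromen-2-one
Conditions: TBSCl (2.5 equiv), imidazole, DMF, rt
Reagents that add atoms: tert-butyldimethylsilyl chloride (TBSCl), CC(C)(C)[Si](C)(C)Cl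
Why: Imidazole-promoted silylation (silyl ether formation) caps both phenols with groups that tolerate hydride, Lewis acid, NBS and NaH and are later removed by fluoride without acid.

Step 2
Reactants: 2 7,8-bis(TBSO)-2H-chromen-2-one
Product: 3 7,8-bis(TBSO)-2H-chromen-2-ol (racemic lactol)
Conditions: iBu2AlH (1.1 equiv), CH2Cl2, −78 °C; aq. potassium sodium tartrate
Reagents that add atoms: none
Why: Half-reduction of the lactone with iBu2AlH at −78 °C stops at the aluminium hemiacetal, which gives the lactol on work-up (lactone-to-lactol reduction).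

Step 3
Reactants: 3 7,8-bis(TBSO)-2H-chromen-2-ol
Product: 4 2-ethoxy-7,8-bis(TBSO)-2H-chromene (racemic acetal)
Conditions: EtOH, pyridinium p-toluenesulfonate (cat.), 4 Å MS, rt
Reagents that add atoms: ethanol, CCO
Why: Acid-catalysed acetalization of the lactol proceeds through the oxygen-stabilized chromenylium ion and turns the hydroxyl into the ethoxy leaving group needed next.

Step 4
Reactants: 4 2-ethoxy-7,8-bis(TBSO)-2H-chromene; 5 [4-(TBSO)phenyl]boronic acid
Product: 7 (S)-7,8-bis(TBSO)-2-[4-(TBSO)phenyl]-2H-chromene, via diethyl arylboronate 6 (not isolated)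
Conditions: 5, EtOH, PhMe, azeotropic drying; then 4, N,N-dibenzyltartramic acid (one enantiomer, 10 mol %), Yb(OTf)3 (cat.), EtOAc, −20 °C
Reagents that add atoms: none
Why: Enantioselective boronate addition to a chromene acetal: the tartaric-acid-derived catalyst exchanges onto boron, Yb(OTf)3 ionizes the acetal to the chromenylium ion and the aryl group is transferred to C2, so that the C2 stereocentre (S) is set by the catalyst.

Step 5
Reactants: 7 (S)-7,8-bis(TBSO)-2-[4-(TBSO)phenyl]-2H-chromene
Product: 8 (2R,3S,4R)-3-bromo-7,8-bis(TBSO)-2-[4-(TBSO)phenyl]chroman-4-ol (2,3-trans-3,4-trans)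
Conditions: NBS (1.05 equiv), DME–H2O (4:1), 0 °C, dark
Reagents that add atoms: N-bromosuccinimide, O=C1CCC(=O)N1Br; water, O
Why: Bromohydrin formation by anti addition: the bromonium ion forms at C3 on the face opposite the C2 aryl group and water opens it at the benzylic C4 trans to bromine, which sets C3 (S) and C4 (R) by substrate control.

Step 6
Reactants: 8 (2R,3S,4R)-bromohydrin
Product: 10 (2R,3R,4S)-7,8-bis(TBSO)-2-[4-(TBSO)phenyl]chromane-3,4-diol (tris-TBS epioritin-4β-ol), via cis-epoxide 9 (not isolated)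
Conditions: NaH, THF, 0 °C; then H2O, AcOH to pH 5, 0 °C to rt
Reagents that add atoms: water, O
Why: Intramolecular Williamson etherification (the C4 alkoxide displaces the C3 bromide with inversion) places the oxirane on the face of the C2 aryl group, and acid-assisted anti opening by water at the benzylic C4 (inversion) then gives the 2,3-cis-3,4-trans diol with C3 (R) and C4 (S).

Step 7
Reactants: 10 tris-TBS epioritin-4β-ol
Product: 11 (2R,3R,4S)-2-(4-hydroxyphenyl)chromane-3,4,7,8-tetrol (epioritin-4β-ol)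
Conditions: Bu4NF (3.5 equiv), AcOH (3.5 equiv), THF, 0 °C, Ar
Reagents that add atoms: none
Why: Fluoride-mediated cleavage of the three aryl silyl ethers, buffered with AcOH, frees the phenols without acid or strong base, so the benzylic C4–OH keeps its configuration.

Step 8
Reactants: 11 epioritin-4β-ol
Product: 12 (2R,3S,4S)-4-(benzylsulfanyl)-2-(4-hydroxyphenyl)chromane-3,7,8-triol (4β-benzylsulfanylepioritin)
Conditions: BnSH (10 equiv), HCl (0.2 M), dioxane, 40 °C, Ar
Reagents that add atoms: phenylmethanethiol (BnSH), SCc1ccccc1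
Why: Acid-catalysed thiolysis (SN1 substitution through the C4 benzylic cation): the thiol adds anti to the axial 3-OH of the 2,3-cis cation and should give the 3,4-trans thioether with C4 (S).

Step 9
Reactants: 12 4β-benzylsulfanylepioritin; 11 epioritin-4β-ol (in excess)
Product: 13 epioritin-(4β→6)-epioritin-4β-ol (target)
Conditions: AgBF4 (2.5 equiv), 11 (4 equiv), THF, 0 °C, dark, Ar; Sephadex LH-20
Reagents that add atoms: none
Why: Monovalent silver binds the sulfur of 12 and the C4–S bond ionizes with help from the para O7 and ortho O1 lone pairs of ring A, giving a flavan-4-yl cation (protonated para-quinone methide) that C6 of 11 captures in a Friedel–Crafts alkylation, followed by proton loss. The closest known reaction type is the AgBF4-promoted coupling of 4-benzylsulfanylflavan-3-ols with phenolic flavan nucleophiles used for biomimetic proanthocyanidin synthesis. No ring is closed. The new stereocentre, C4 of the upper unit, is set by substrate control: the arene adds to the half-chair cation anti to the axial 3-OH and opposite the C2 aryl group of the 2,3-cis unit, which should give the 3,4-trans (4S) linkage. The step needs attack by C6 and not by C5, ring B or a hydroxyl oxygen, and ionization of C–S but not of the C4–OH of 11; C6 is ortho to the 7-OH, para to O1 and unhindered, whereas C5 is peri to C4 and activated by O8 alone, and silver is selective for sulfur. The excess of 11 limits further alkylation of 13.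

**Compound list**
1 | daphnetin (7,8-dihydroxy-2H-chromen-2-one) | O=c1ccc2ccc(O)c(O)c2o1 | starting material
2 | 7,8-bis(tert-butyldimethylsilyloxy)-2H-chromen-2-one | O=c1ccc2ccc(O[Si](C)(C)C(C)(C)C)c(O[Si](C)(C)C(C)(C)C)c2o1 | intermediate
3 | 7,8-bis(tert-butyldimethylsilyloxy)-2H-chromen-2-ol (racemic lactol) | OC1C=Cc2ccc(O[Si](C)(C)C(C)(C)C)c(O[Si](C)(C)C(C)(C)C)c2O1 | intermediate
4 | 2-ethoxy-7,8-bis(tert-butyldimethylsilyloxy)-2H-chromene (racemic acetal) | CCOC1C=Cc2ccc(O[Si](C)(C)C(C)(C)C)c(O[Si](C)(C)C(C)(C)C)c2O1 | intermediate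
5 | [4-(tert-butyldimethylsilyloxy)phenyl]boronic acid | CC(C)(C)[Si](C)(C)Oc1ccc(B(O)O)cc1 | starting material
6 | diethyl [4-(tert-butyldimethylsilyloxy)phenyl]boronate | CCOB(OCC)c1ccc(O[Si](C)(C)C(C)(C)C)cc1 | intermediate
7 | (S)-7,8-bis(tert-butyldimethylsilyloxy)-2-[4-(tert-butyldimethylsilyloxy)phenyl]-2H-chromene | c1cc2c(c(O[Si](C)(C)C(C)(C)C)c1O[Si](C)(C)C(C)(C)C)O[C@H](c1ccc(O[Si](C)(C)C(C)(C)C)cc1)C=C2 | intermediate
8 | (2R,3S,4R)-3-bromo-7,8-bis(tert-butyldimethylsilyloxy)-2-[4-(tert-butyldimethylsilyloxy)phenyl]chroman-4-ol (bromine trans to the aryl group, hydroxyl trans to bromine) | c1cc2c(c(O[Si](C)(C)C(C)(C)C)c1O[Si](C)(C)C(C)(C)C)O[C@H](c1ccc(O[Si](C)(C)C(C)(C)C)cc1)[C@@H](Br)[C@@H]2O | intermediate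
9 | (2R,3R,4R)-3,4-epoxy-7,8-bis(tert-butyldimethylsilyloxy)-2-[4-(tert-butyldimethylsilyloxy)phenyl]chromane (oxirane cis to the C2 aryl group) | c1cc2c(c(O[Si](C)(C)C(C)(C)C)c1O[Si](C)(C)C(C)(C)C)O[C@H](c1ccc(O[Si](C)(C)C(C)(C)C)cc1)[C@@H]1O[C@H]21 | intermediate
10 | (2R,3R,4S)-7,8-bis(tert-butyldimethylsilyloxy)-2-[4-(tert-butyldimethylsilyloxy)phenyl]chromane-3,4-diol (2,3-cis-3,4-trans) | c1cc2c(c(O[Si](C)(C)C(C)(C)C)c1O[Si](C)(C)C(C)(C)C)O[C@H](c1ccc(O[Si](C)(C)C(C)(C)C)cc1)[C@H](O)[C@H]2O | intermediate
11 | (2R,3R,4S)-2-(4-hydroxyphenyl)chromane-3,4,7,8-tetrol (epioritin-4β-ol) | Oc1ccc2c(c1O)O[C@H](c1ccc(O)cc1)[C@H](O)[C@H]2O | intermediate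
12 | (2R,3S,4S)-4-(benzylsulfanyl)-2-(4-hydroxyphenyl)chromane-3,7,8-triol (4β-benzylsulfanylepioritin) | Oc1ccc([C@H]2Oc3c(ccc(O)c3O)[C@H](SCc3ccccc3)[C@H]2O)cc1 | intermediate
13 | (2R,3R,4S)-2-(4-hydroxyphenyl)-6-[(2R,3R,4S)-3,7,8-trihydroxy-2-(4-hydroxyphenyl)chroman-4-yl]chromane-3,4,7,8-tetrol (epioritin-(4β→6)-epioritin-4β-ol) | Oc1ccc([C@H]2Oc3c(ccc(O)c3O)[C@H](c3cc4c(c(O)c3O)O[C@H](c3ccc(O)cc3)[C@H](O)[C@H]4O)[C@H]2O)cc1 | target

**Count.** Total steps: 9. Longest linear sequence: 9 steps (1 → 2 → 3 → 4 → 7 → 8 → 10 → 11 → 12 → 13); compound 11 serves both as the precursor of 12 and as the nucleophile of step 9.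

**Steps most likely to fail**

Step 9. What may go wrong is further alkylation of the product by a second cation (chain growth), capture of the cation by a hydroxyl oxygen, and epimerization at C4 of the lower unit by the HBF4 that is released. The fallback changes the electrophile from the thioether to the silyl-protected epoxide. It sets out from bromohydrin 8 and from 11: NaH in THF converts 8 into epoxide 9, the salts are filtered off, and the solution is added to 11 (3 equiv) in hexafluoroisopropanol at 0 °C. Hydrogen-bond activation should open the oxirane at C4 for a Friedel–Crafts attack by C6 of 11 with inversion, giving the upper-unit tris-silyl ether of the target F1. Its silylated ring A is a poor nucleophile and no strong acid is formed, so chain growth and epimerization should be suppressed. Bu4NF/AcOH in THF then removes the silyl groups and the route comes back at 13.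

Step 4. What may go wrong is low enantioselectivity, erosion of the C2 configuration through reversible Lewis-acid ionization of the C2–O bond of the product, or aryl transfer to C4 of the chromenylium ion. The fallback is a racemic arylation followed by enzymatic kinetic resolution. It sets out from acetal 4 and boronate 6: BF3·OEt2 in CH2Cl2 at −78 °C should give the racemic chromene F2, and NBS in DME–H2O as in step 5 the racemic trans,trans-bromohydrin F3. Burkholderia cepacia lipase with vinyl acetate in tBuOMe at 30 °C is expected, by the empirical size rule for lipase acylation of secondary alcohols, to acylate the (4S)-enantiomer to the (2S,3S,4S)-acetate F4 and to leave the (2R,3S,4R)-alcohol. This alcohol is separated by chromatography and the route comes back at 8.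

Step 6. What may go wrong is rearrangement of the very labile epoxide to a ketone by hydride shift, loss of anti selectivity in its opening, or failure of the diequatorial bromohydrin to reach the diaxial geometry needed for ring closure. The fallback replaces steps 5 and 6 by inversion at C3 through oxidation and reduction, followed by benzylic oxidation. It sets out from chromene 7: BH3·SMe2 in THF at 0 °C should give the alkylborane F5 with boron at C3 trans to the aryl group, and NaBO3·4H2O oxidizes it to the 2,3-trans flavan-3-ol F6. Dess–Martin periodinane in CH2Cl2 gives the flavan-3-one F7. LiBH(sBu)3 in THF at −78 °C adds hydride anti to the C2 aryl group and should give the 2,3-cis flavan-3-ol F8. DDQ in wet CH2Cl2 at rt then oxidizes the benzylic C4, water adds anti to the 3-OH, and the route comes back at 10.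

**Further compounds**
F1 | step 9 | upper-unit 7,8,4'-tris-O-TBS ether of epioritin-(4β→6)-epioritin-4β-ol | CC(C)(C)[Si](C)(C)Oc1ccc([C@H]2Oc3c(ccc(O[Si](C)(C)C(C)(C)C)c3O[Si](C)(C)C(C)(C)C)[C@H](c3cc4c(c(O)c3O)O[C@H](c3ccc(O)cc3)[C@H](O)[C@H]4O)[C@H]2O)cc1
F2 | step 4 | racemic 7,8-bis(TBSO)-2-[4-(TBSO)phenyl]-2H-chromene | c1cc2c(c(O[Si](C)(C)C(C)(C)C)c1O[Si](C)(C)C(C)(C)C)OC(c1ccc(O[Si](C)(C)C(C)(C)C)cc1)C=C2
F3 | step 4 | racemic 2,3-trans-3,4-trans-3-bromo-7,8-bis(TBSO)-2-[4-(TBSO)phenyl]chroman-4-ol (both enantiomers) | c1cc2c(c(O[Si](C)(C)C(C)(C)C)c1O[Si](C)(C)C(C)(C)C)O[C@H](c1ccc(O[Si](C)(C)C(C)(C)C)cc1)[C@@H](Br)[C@@H]2O.c1cc2c(c(O[Si](C)(C)C(C)(C)C)c1O[Si](C)(C)C(C)(C)C)O[C@@H](c1ccc(O[Si](C)(C)C(C)(C)C)cc1)[C@H](Br)[C@H]2O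
F4 | step 4 | (2S,3S,4S)-3-bromo-7,8-bis(TBSO)-2-[4-(TBSO)phenyl]chroman-4-yl acetate | c1cc2c(c(O[Si](C)(C)C(C)(C)C)c1O[Si](C)(C)C(C)(C)C)O[C@@H](c1ccc(O[Si](C)(C)C(C)(C)C)cc1)[C@H](Br)[C@H]2OC(C)=O
F5 | step 6 | 2,3-trans-7,8-bis(TBSO)-2-[4-(TBSO)phenyl]chroman-3-ylborane (boron trans to the aryl group) | c1cc2c(c(O[Si](C)(C)C(C)(C)C)c1O[Si](C)(C)C(C)(C)C)O[C@H](c1ccc(O[Si](C)(C)C(C)(C)C)cc1)[C@@H](B)C2
F6 | step 6 | (2R,3S)-7,8-bis(TBSO)-2-[4-(TBSO)phenyl]chroman-3-ol (2,3-trans) | c1cc2c(c(O[Si](C)(C)C(C)(C)C)c1O[Si](C)(C)C(C)(C)C)O[C@H](c1ccc(O[Si](C)(C)C(C)(C)C)cc1)[C@@H](O)C2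
F7 | step 6 | (2R)-7,8-bis(TBSO)-2-[4-(TBSO)phenyl]chroman-3-one | c1cc2c(c(O[Si](C)(C)C(C)(C)C)c1O[Si](C)(C)C(C)(C)C)O[C@H](c1ccc(O[Si](C)(C)C(C)(C)C)cc1)C(=O)C2
F8 | step 6 | (2R,3R)-7,8-bis(TBSO)-2-[4-(TBSO)phenyl]chroman-3-ol (2,3-cis) | c1cc2c(c(O[Si](C)(C)C(C)(C)C)c1O[Si](C)(C)C(C)(C)C)O[C@H](c1ccc(O[Si](C)(C)C(C)(C)C)cc1)[C@H](O)C2
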